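## Retrosynthetic overview

- Locants used below: ring A is the carbocycle C1–C5–C6–C7–C8–C9–C10 (C1 carries OH and the crotonoyl chain C2–C3=C4–C15, C5 the ester oxygen, C9 OH, C10 the methyl C14); ring B is the lactone O–C6/C7–C11(=C13)–C12.
- Late disconnections: O–Si bonds; C2 enone from a propargylic pivalate on C2≡C3 (gold-catalysed acyloxy shift and hydrolysis); C5 ester by acylation; ring B with C5–OH from the C5=C6 alkene and a C12 acrylic acid (epoxidation, 5-exo lactonisation); C11=C13 by Mannich reaction and elimination; C9–OH by C1–OH-directed reduction; C1 carbinol by acetylide addition to a C1 ketone.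
- Key disconnection: C7–C8 and C10–C1 of dienone 7, made together by a gold-catalysed (4+3) annulation (acyloxy shift, cyclopropanation, Cope rearrangement) of propargyl pivalate 2 (C8–C9–C10 and C14) with vinylketene silyl acetal 4 (C7=C6–C5=C1 with C11, C12), which is one step from dimethyl hex-3-enedioate; alkyne 2 is used a second time to bring in C2–C4 and C15.
- Enabling feature: in ring A the oxygenated C9 lies between C8H2 and C10 and faces, 1,4 across the ring, the vicinally oxygenated C5–C6 pair next to the oxygenated C1. This is a cyclohept-4-enone pattern (C9 carbonyl, latent C5=C6 alkene) whose C1 can be a ketene-acetal carbon, and the cis C7/C10 substituents match the boat geometry of a divinylcyclopropane Cope rearrangement.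
- Ring order: ring A in step 3, ring B in step 11.

Key step: step 3

Remark: the enantiomer of the chiral gold catalyst that leads from diene 4 to (1S,4S)-7 is identified by a test reaction, and because 2 is enantiopure any minor enantiomer becomes a separable diastereomer of 8 in step 4. DTBM-SEGPHOS = 5,5'-bis[bis(3,5-di-tert-butyl-4-methoxyphenyl)phosphino]-4,4'-bi-1,3-benzodioxole.

## Route

Step 1
Reactants: 1 (2S)-but-3-yn-2-ol
Product: 2 (2S)-but-3-yn-2-yl pivalate
Conditions: t-BuCOCl, pyridine, DMAP (cat.), CH2Cl2, 0 °C → rt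
Reagents that add atoms: pivaloyl chloride, CC(C)(C)C(=O)Cl
Why: DMAP-catalysed O-acylation of a secondary alcohol with an acid chloride, which does not touch the stereocentre.

Step 2
Reactants: 3 dimethyl (3E)-hex-3-enedioate
Product: 4 methyl (3E)-6-[(tert-butyldimethylsilyl)oxy]-6-methoxyhexa-3,5-dienoate
Conditions: LiN(iPr)2 (1.0 equiv), THF, −78 °C; then TBSCl, DMPU, −78 → 0 °C; non-aqueous work-up
Reagents that add atoms: tert-butyldimethylsilyl chloride, CC(C)(C)[Si](C)(C)Cl
Why: Kinetic α-deprotonation of one ester gives the lithium dienolate, which is O-silylated to the vinylketene silyl acetal (silyl ketene acetal formation); the existing E alkene is carried over unchanged, and the ketene-acetal geometry is irrelevant because both substituents on that carbon are oxygen.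

Step 3
Reactants: 4 methyl (3E)-6-[(tert-butyldimethylsilyl)oxy]-6-methoxyhexa-3,5-dienoate; 2 (2S)-but-3-yn-2-yl pivalate
Product: 7 methyl 2-[(1S,4S)-4-methyl-5-oxo-3-(pivaloyloxy)cyclohepta-2,6-dien-1-yl]acetate, via cis-divinylcyclopropane 5 (not isolated), via silyl methyl ketal 6 (not isolated)
Conditions: (AuCl)2[DTBM-SEGPHOS] (2.5 mol %, using the enantiomer that gives (1S,4S)-7), AgSbF6 (5 mol %), 2,6-di-tert-butylpyridine (5 mol %), CH2Cl2, −20 → 40 °C; then aq. citric acid, THF, 0 °C
Reagents that add atoms: none
Why: Proposed new method: the cationic monovalent gold catalyst triggers a Rautenstrauch-type 1,2-pivaloyloxy shift in 2 to a catalyst-bound vinylcarbenoid (carbene carbon C8, Z-enol pivalate C9=C10), which cyclopropanates the electron-rich C6=C7 bond of 4 to give cis-divinylcyclopropane 5, and 5 undergoes a Cope rearrangement through the boat transition state (C6–C8 breaks, C10–C1 forms) to ketal 6, which the mild acidic work-up hydrolyses to ketone 7. The closest known reaction types are the gold-catalysed formal (4+3) annulation of propargyl esters with 1,3-dienes and the rhodium vinylcarbenoid cyclopropanation/Cope annulation of alkoxy- and silyloxybutadienes; a vinylketene silyl acetal whose reacting alkene is E-disubstituted has not been used in either. Ring A closes by [3,3]-sigmatropic ring expansion of the three-membered ring that the (2+1) carbene transfer first makes. C7 is fixed by stereospecific carbene addition to the E alkene (the CH2CO2Me arm trans to both alkenyl groups) and C10 by the Z-enol ester geometry (methyl trans to C8) relayed through the boat, so that the C7 arm and the C10 methyl end cis; the absolute sense comes from the chiral bisphosphine on gold during cyclopropanation. The step needs site selectivity (C6=C7 over the ketene-acetal bond C5=C1), head-to-tail regiochemistry (C8 to C7, C10 to C1) and a cis-divinyl cyclopropane: C7 is the most nucleophilic terminus of the vinylketene acetal, bonding at the carbene carbon followed by a pericyclic shift fixes the regiochemistry, and the dienyl substituent on C6 should take the position cis to the carbenoid alkenyl group as alkene substituents do in these cyclopropanations. Because both substituents on C1 are oxygen no diene geometry has to be controlled there, and C1 emerges as a ketone while C9 stays masked as the enol ester, which keeps the two carbonyls flanking C10 differentiated.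

Step 4
Reactants: 7 methyl 2-[(1S,4S)-4-methyl-5-oxo-3-(pivaloyloxy)cyclohepta-2,6-dien-1-yl]acetate; 2 (2S)-but-3-yn-2-yl pivalate
Product: 8 methyl 2-[(1S,4R,5R)-5-hydroxy-4-methyl-3-(pivaloyloxy)-5-[(3S)-3-(pivaloyloxy)but-1-yn-1-yl]cyclohepta-2,6-dien-1-yl]acetate
Conditions: 2 (1.5 equiv), LiN(iPr)2, THF, −78 °C; CeCl3, −78 °C; then 7; sat. aq. NH4Cl, −78 °C → rt
Reagents that add atoms: none
Why: 1,2-Addition of a cerium acetylide to the C1 ketone (organocerium addition, which suppresses enolisation at C10); the nucleophile enters anti to the C10 methyl and the C7 arm, which both lie on the same face of the nearly flat dienone, so the alkynyl group ends trans and the new hydroxyl cis to the C10 methyl.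

Step 5
Reactants: 8 the C1 alkynyl carbinol
Product: 9 β-hydroxy ketone (C9 ketone, C8 methylene)
Conditions: K2CO3 (0.3 equiv), MeOH, −10 °C, short reaction time; pH 7 buffer
Reagents that add atoms: none
Why: Methanolysis (transesterification) of the activated enol ester releases the C9 ketone by protonation at C8, while the hindered alkyl pivalate and the methyl ester are unaffected under these brief, cold conditions.

Step 6
Reactants: 9 β-hydroxy ketone
Product: 10 anti-1,3-diol (C9–OH trans to C1–OH)
Conditions: Me4NBH(OAc)3, MeCN/AcOH, −30 °C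
Reagents that add atoms: none
Why: Evans–Saksena hydroxyl-directed reduction: the tertiary C1 hydroxyl binds boron and delivers hydride intramolecularly to the face of the C9 carbonyl on which it sits, which gives the 1,3-anti diol with C9–OH trans to C1–OH and to the C10 methyl.

Step 7
Reactants: 10 anti-1,3-diol
Product: 11 bis(triethylsilyl) ether
Conditions: TESOTf (3 equiv), 2,6-lutidine, CH2Cl2, −78 → 0 °C
Reagents that add atoms: triethylsilyl trifluoromethanesulfonate, CC[Si](CC)(CC)OS(=O)(=O)C(F)(F)F
Why: Silyl triflate silylation protects both the secondary and the hindered tertiary hydroxyl, so that C1–OH cannot direct the later epoxidation or cyclise in step 13 and C9–OH cannot be acylated in step 12.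

Step 8
Reactants: 11 bis(triethylsilyl) ether
Product: 12 Mannich base (dimethylaminomethyl group on C11)
Conditions: LiN(iPr)2 (1.1 equiv), THF, −78 °C; [CH2=NMe2]I, −78 °C → rt
Reagents that add atoms: Eschenmoser's salt (N,N-dimethylmethylideneammonium iodide), C=[N+](C)C.[I-]
Why: Mannich aminomethylation of the methyl ester enolate with Eschenmoser's salt, done at a stage with no free hydroxyl; the configuration created at C11 is of no consequence because it is removed in step 9.

Step 9
Reactants: 12 Mannich base
Product: 14 acrylate ester (C11=C13 in place), via trimethylammonium iodide 13 (not isolated)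
Conditions: MeI, MeOH, rt; then aq. NaHCO3, CH2Cl2, rt
Reagents that add atoms: none
Why: Exhaustive N-methylation followed by E1cB (Hofmann-type) elimination of trimethylamine from the β-ammonio ester gives the 2-substituted acrylate.

Step 10
Reactants: 14 acrylate ester
Product: 15 acrylic acid
Conditions: LiOH, THF/H2O, 0 °C → rt; then dilute HCl to pH 4
Reagents that add atoms: lithium hydroxide, [Li+].[OH-]
Why: Saponification of the methyl ester, which should be much faster than hydrolysis of the secondary pivalate, and the silyl ethers tolerate cold aqueous LiOH.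

Step 11
Reactants: 15 acrylic acid
Product: 17 α-methylene hydroxy lactone (C5–OH trans to the lactone oxygen), via epoxy acid 16 (not isolated)
Conditions: mCPBA, CH2Cl2, 0 °C → rt
Reagents that add atoms: 3-chloroperoxybenzoic acid, OOC(=O)c1cccc(Cl)c1
Why: Prilezhaev epoxidation followed by 5-exo opening of the epoxide by the tethered carboxylic acid (epoxy-acid lactonisation): in the conformer that keeps the C1 silyloxy group and the C7 arm pseudoequatorial the ring folds away from the face opposite to them, so the peracid should attack that face past the slim alkynyl group, and the carboxyl then opens the epoxide at C6 with inversion to give the cis-fused γ-lactone with C5–OH trans to the lactone oxygen.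

Step 12
Reactants: 17 α-methylene hydroxy lactone; 18 (2S)-2-methylbutanoic anhydride
Product: 19 C5 (2S)-2-methylbutanoate
Conditions: 18 (3 equiv), DMAP (0.3 equiv), Et3N, CH2Cl2, 0 °C → rt
Reagents that add atoms: none
Why: DMAP-catalysed acylation (Steglich-type acyl transfer) of the only free hydroxyl by the enantiopure anhydride brings in the (S)-2-methylbutanoyl stereocentre without a ketene pathway that could racemise it.

Step 13
Reactants: 19 C5 (2S)-2-methylbutanoate
Product: 21 bis(triethylsilyl) ether of the target, via allenyl pivalate 20 (not isolated)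
Conditions: Ph3PAuNTf2 (5 mol %), butan-2-one, H2O (5 equiv), rt
Reagents that add atoms: none
Why: Gold-catalysed [3,3]-acyloxy shift of the internal propargylic pivalate to the allenyl pivalate and its hydrolysis in the flask (Meyer–Schuster-type rearrangement of a propargylic ester) should give the thermodynamic (E)-enone with the carbonyl on C2, and the silyl ether on C1 prevents the oxygen there from cyclising onto the allene.

Step 14
Reactants: 21 bis(triethylsilyl) ether of the target
Product: 22 CNP0331957.1
Conditions: HF·pyridine, pyridine, THF, 0 °C → rt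
Reagents that add atoms: none
Why: Fluoride-mediated cleavage of both triethylsilyl ethers under buffered, mildly acidic conditions that leave the α-methylene lactone, the enone and the ester intact.

## Compound list

1 | (2S)-but-3-yn-2-ol | C#C[C@H](C)O | starting material
2 | (2S)-but-3-yn-2-yl pivalate (2,2-dimethylpropanoate) | C#C[C@H](C)OC(=O)C(C)(C)C | intermediate
3 | dimethyl (3E)-hex-3-enedioate | COC(=O)C/C=C/CC(=O)OC | starting material
4 | methyl (3E)-6-[(tert-butyldimethylsilyl)oxy]-6-methoxyhexa-3,5-dienoate (ketene-acetal geometry not controlled) | COC(=O)C/C=C/C=C(OC)O[Si](C)(C)C(C)(C)C | intermediate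
5 | methyl 2-{2-[2-(tert-butyldimethylsilyloxy)-2-methoxyethenyl]-3-[(1Z)-1-(pivaloyloxy)prop-1-en-1-yl]cyclopropyl}acetate, the two alkenyl groups cis to each other and trans to the CH2CO2Me arm | COC(=O)C[C@H]1[C@H](C=C(OC)O[Si](C)(C)C(C)(C)C)[C@@H]1/C(OC(=O)C(C)(C)C)=C/C | intermediate (not isolated)
6 | methyl 2-[(1S,4S)-5-(tert-butyldimethylsilyloxy)-5-methoxy-4-methyl-3-(pivaloyloxy)cyclohepta-2,6-dien-1-yl]acetate (mixture at the ketal carbon) | COC(=O)C[C@H]1C=CC(OC)(O[Si](C)(C)C(C)(C)C)[C@@H](C)C(OC(=O)C(C)(C)C)=C1 | intermediate (not isolated)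
7 | methyl 2-[(1S,4S)-4-methyl-5-oxo-3-(pivaloyloxy)cyclohepta-2,6-dien-1-yl]acetate (C7 arm and C10 methyl cis) | COC(=O)C[C@H]1C=CC(=O)[C@@H](C)C(OC(=O)C(C)(C)C)=C1 | intermediate
8 | methyl 2-[(1S,4R,5R)-5-hydroxy-4-methyl-3-(pivaloyloxy)-5-[(3S)-3-(pivaloyloxy)but-1-yn-1-yl]cyclohepta-2,6-dien-1-yl]acetate (C1–OH cis to the C10 methyl and the C7 arm) | COC(=O)C[C@H]1C=C[C@](O)(C#C[C@H](C)OC(=O)C(C)(C)C)[C@@H](C)C(OC(=O)C(C)(C)C)=C1 | intermediate
9 | methyl 2-{5-hydroxy-4-methyl-3-oxo-5-[(3S)-3-(pivaloyloxy)but-1-yn-1-yl]cyclohept-6-en-1-yl}acetate, ring configuration as in 8 | COC(=O)C[C@H]1C=C[C@](O)(C#C[C@H](C)OC(=O)C(C)(C)C)[C@@H](C)C(=O)C1 | intermediate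
10 | methyl 2-{3,5-dihydroxy-4-methyl-5-[(3S)-3-(pivaloyloxy)but-1-yn-1-yl]cyclohept-6-en-1-yl}acetate, C9–OH (position 3) trans to C1–OH (position 5) and to the methyl | COC(=O)C[C@H]1C=C[C@](O)(C#C[C@H](C)OC(=O)C(C)(C)C)[C@@H](C)[C@H](O)C1 | intermediate
11 | 3,5-bis-O-triethylsilyl ether of 10 | COC(=O)C[C@H]1C=C[C@](O[Si](CC)(CC)CC)(C#C[C@H](C)OC(=O)C(C)(C)C)[C@@H](C)[C@H](O[Si](CC)(CC)CC)C1 | intermediate
12 | methyl 3-(dimethylamino)-2-(ring of 11)propanoate (Mannich base, both C11 epimers) | COC(=O)C(CN(C)C)[C@H]1C=C[C@](O[Si](CC)(CC)CC)(C#C[C@H](C)OC(=O)C(C)(C)C)[C@@H](C)[C@H](O[Si](CC)(CC)CC)C1 | intermediate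
13 | N-methyl ammonium iodide of 12 | COC(=O)C(C[N+](C)(C)C)[C@H]1C=C[C@](O[Si](CC)(CC)CC)(C#C[C@H](C)OC(=O)C(C)(C)C)[C@@H](C)[C@H](O[Si](CC)(CC)CC)C1.[I-] | intermediate (not isolated)
14 | methyl 2-(ring of 11)prop-2-enoate | COC(=O)C(=C)[C@H]1C=C[C@](O[Si](CC)(CC)CC)(C#C[C@H](C)OC(=O)C(C)(C)C)[C@@H](C)[C@H](O[Si](CC)(CC)CC)C1 | intermediate
15 | 2-(ring of 11)prop-2-enoic acid | OC(=O)C(=C)[C@H]1C=C[C@](O[Si](CC)(CC)CC)(C#C[C@H](C)OC(=O)C(C)(C)C)[C@@H](C)[C@H](O[Si](CC)(CC)CC)C1 | intermediate
16 | epoxy acid: 15 with a cis C5–C6 epoxide on the face opposite to C1–OSiEt3 and the C7 arm | OC(=O)C(=C)[C@H]1[C@@H]2O[C@@H]2[C@](O[Si](CC)(CC)CC)(C#C[C@H](C)OC(=O)C(C)(C)C)[C@@H](C)[C@H](O[Si](CC)(CC)CC)C1 | intermediate (not isolated)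
17 | 8-hydroxy-6-methyl-3-methylidene-7-[(3S)-3-(pivaloyloxy)but-1-yn-1-yl]-5,7-bis(triethylsilyloxy)octahydro-2H-cyclohepta[b]furan-2-one, cis-fused, the six ring stereocentres arranged as in 22 | C=C1C(=O)O[C@@H]2[C@H]1C[C@@H](O[Si](CC)(CC)CC)[C@H](C)[C@@](O[Si](CC)(CC)CC)(C#C[C@H](C)OC(=O)C(C)(C)C)[C@H]2O | intermediate
18 | (2S)-2-methylbutanoic anhydride | CC[C@H](C)C(=O)OC(=O)[C@@H](C)CC | starting material
19 | 8-O-[(2S)-2-methylbutanoyl] ester of 17 | C=C1C(=O)O[C@@H]2[C@H]1C[C@@H](O[Si](CC)(CC)CC)[C@H](C)[C@@](O[Si](CC)(CC)CC)(C#C[C@H](C)OC(=O)C(C)(C)C)[C@H]2OC(=O)[C@@H](C)CC | intermediate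
20 | allenyl pivalate: 19 with the side chain on C1 rearranged to 1-(pivaloyloxy)buta-1,2-dien-1-yl | C=C1C(=O)O[C@@H]2[C@H]1C[C@@H](O[Si](CC)(CC)CC)[C@H](C)[C@@](O[Si](CC)(CC)CC)(C(OC(=O)C(C)(C)C)=C=CC)[C@H]2OC(=O)[C@@H](C)CC | intermediate (not isolated)
21 | 5,7-bis-O-triethylsilyl ether of 22 | C=C1C(=O)O[C@@H]2[C@H]1C[C@@H](O[Si](CC)(CC)CC)[C@H](C)[C@@](O[Si](CC)(CC)CC)(C(=O)/C=C/C)[C@H]2OC(=O)[C@@H](C)CC | intermediate
22 | (3aS,5R,6S,7S,8S,8aR)-7-[(2E)-but-2-enoyl]-5,7-dihydroxy-6-methyl-3-methylidene-2-oxooctahydro-2H-cyclohepta[b]furan-8-yl (2S)-2-methylbutanoate (CNP0331957.1) | C=C1C(=O)O[C@@H]2[C@H]1C[C@@H](O)[C@H](C)[C@@](O)(C(=O)/C=C/C)[C@H]2OC(=O)[C@@H](C)CC | target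

## Step count and risks

Total: 14 steps. Longest linear sequence: 13 steps (3 → 22, steps 2–14); step 1 supplies 2 for steps 3 and 4.

Steps most likely to fail:

1. Step 3 (proposed new method). The ketene acetal 4 may be desilylated or ionised by the Lewis-acidic gold cation before carbene transfer. Stepwise zwitterionic capture at C7 may divert material to cyclopentenes or open-chain vinylogous alkylation products, and enantiofacial control may be poor. The fallback sets out from 2 and comes back at 7. It replaces the ketene acetal by a 1-silyloxy diene, the diene class on which vinylcarbenoid cyclopropanation/Cope annulations are documented, and raises C1 to the ketone level afterwards. Cross-metathesis of methyl pent-4-enoate with crotonaldehyde (second-generation Grubbs catalyst, CH2Cl2, 40 °C) gives methyl (E)-6-oxohex-4-enoate F1. Soft γ-enolisation (TBSOTf, Et3N, Et2O, 0 °C) gives methyl (3E,5E)-6-(tert-butyldimethylsilyloxy)hexa-3,5-dienoate F2. Compound 2 and F2 under the gold conditions of step 3 (ligand enantiomer as required), without the acidic work-up, should give the cycloheptadienyl silyl ether F3. HF·pyridine removes the allylic silyl group to give the allylic alcohol F4, and Dess–Martin periodinane oxidises it to 7.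

2. Step 11. The peracid may attack the face of C5=C6 that carries the C1 silyloxy group and the C7 arm (poor facial selectivity). The carboxyl then cannot open the epoxide at C6 and the C5/C6 configuration is lost. The fallback sets out from 15 and comes back at 17, and uses hydroxyl delivery instead of steric bias. Selective acidic cleavage of the secondary C9 silyl ether (PPTS, MeOH, 0 °C; the tertiary C1 silyl ether is much slower) gives the C9 alcohol F5. VO(acac)2 and t-BuOOH (CH2Cl2, 0 °C) then deliver the epoxide oxygen from the face of the C9 hydroxyl, which is the required face, to give the epoxy acid F6. This lactonises as in step 11 to the dihydroxy lactone F7. The less hindered C9 hydroxyl is re-silylated (TESCl, imidazole, DMF, −20 °C; the C5 hydroxyl next to the quaternary C1 should react far more slowly) to return 17.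

3. Step 5. Methoxide may trigger retro-aldol opening of ring A between C1 and C10 through the free tertiary alkoxide of the β-hydroxy ketone, or epimerise C10. The fallback sets out from 8 and comes back at 9. It blocks the alkoxide temporarily: TMSOTf and 2,6-lutidine (CH2Cl2, −78 °C) give the trimethylsilyl ether F8. K2CO3 in MeOH (−10 °C) cleaves the enol pivalate to the ketone F9, in which the retro-aldol path is closed. Citric acid in MeOH (0 °C) then removes the trimethylsilyl group under acidic conditions to give 9.

Further compounds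
F1 | step 3 | methyl (E)-6-oxohex-4-enoate | COC(=O)CC/C=C/C=O
F2 | step 3 | methyl (3E,5E)-6-(tert-butyldimethylsilyloxy)hexa-3,5-dienoate | COC(=O)C/C=C/C=C/O[Si](C)(C)C(C)(C)C
F3 | step 3 | methyl 2-[5-(tert-butyldimethylsilyloxy)-4-methyl-3-(pivaloyloxy)cyclohepta-2,6-dien-1-yl]acetate, silyloxy group, methyl and CH2CO2Me arm all cis | COC(=O)C[C@H]1C=C[C@@H](O[Si](C)(C)C(C)(C)C)[C@@H](C)C(OC(=O)C(C)(C)C)=C1
F4 | step 3 | methyl 2-[5-hydroxy-4-methyl-3-(pivaloyloxy)cyclohepta-2,6-dien-1-yl]acetate, configuration as in F3 | COC(=O)C[C@H]1C=C[C@@H](O)[C@@H](C)C(OC(=O)C(C)(C)C)=C1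
F5 | step 11 | 15 with the C9 triethylsilyl ether cleaved to the free C9 alcohol | OC(=O)C(=C)[C@H]1C=C[C@](O[Si](CC)(CC)CC)(C#C[C@H](C)OC(=O)C(C)(C)C)[C@@H](C)[C@H](O)C1
F6 | step 11 | epoxy acid from F5, C5–C6 epoxide on the face of the C9 hydroxyl | OC(=O)C(=C)[C@H]1[C@@H]2O[C@@H]2[C@](O[Si](CC)(CC)CC)(C#C[C@H](C)OC(=O)C(C)(C)C)[C@@H](C)[C@H](O)C1
F7 | step 11 | 17 lacking the C9 triethylsilyl group (C5 and C9 hydroxyls free) | C=C1C(=O)O[C@@H]2[C@H]1C[C@@H](O)[C@H](C)[C@@](O[Si](CC)(CC)CC)(C#C[C@H](C)OC(=O)C(C)(C)C)[C@H]2O
F8 | step 5 | C1 trimethylsilyl ether of 8 | COC(=O)C[C@H]1C=C[C@](O[Si](C)(C)C)(C#C[C@H](C)OC(=O)C(C)(C)C)[C@@H](C)C(OC(=O)C(C)(C)C)=C1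
F9 | step 5 | C1 trimethylsilyl ether of 9 | COC(=O)C[C@H]1C=C[C@](O[Si](C)(C)C)(C#C[C@H](C)OC(=O)C(C)(C)C)[C@@H](C)C(=O)C1
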